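**Plan**

- Labels: unit A (2-linked), unit B (central) and unit C (4-linked) are 8-methoxynaphthalen-1-ol units, each numbered with OH on C1 and OMe on C8.
- Retrosynthesis: after unmasking (three O-benzyl groups, the B8 O-methyl group) the B8–B8a bond is cut, opening ring B4a–B5–B6–B7–B8–B8a to a but-3-enoic acid chain on a benzene ring; then B5=B6 (Wittig), then the biaryl bonds B4–C4 and B2–A2.
- Enabling feature: ring B4a–B5–B6–B7–B8–B8a carries nothing but the B8 oxygen, and B4 is occupied by unit C, so B8a is the only free position ortho to the side chain and this ring can be grown last on a benzene that already holds A and C.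
- Forward: A and C boronates are made from naphthalene-1,8-diol and coupled in turn to the C–I and then the C–Br bond of a benzaldehyde. The C4 acid chain is attached, the methoxy ring of B is closed, and the B8 oxygen (the only acylated one) is methylated before global debenzylation.
- Stereochemistry: the target has no stereocentre; nothing is set or needs protecting.

Key step: step 14

Remark: the target is drawn without axial descriptors; its B4–C4 axis is of the 1,1'-binaphthyl type with only hydrogens in the flanking positions, so the compound is made without control of that axis.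

**Route**

Step 1
Reactants: 1 naphthalene-1,8-diol
Product: 2 8-methoxynaphthalen-1-ol
Conditions: MeI (1.05 equiv), K2CO3 (1.0 equiv), acetone, reflux
Reagents that add atoms: iodomethane, CI
Why: Williamson O-methylation should stop at the monoether, because the remaining hydroxyl is locked in a hydrogen bond to the new peri methoxy oxygen and is much less acidic.

Step 2
Reactants: 2 8-methoxynaphthalen-1-ol
Product: 3 1-methoxy-8-(methoxymethoxy)naphthalene
Conditions: NaH, DMF, 0 °C; MOMCl, 0 °C → rt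
Reagents that add atoms: chloromethyl methyl ether, COCCl
Why: Williamson-type MOM protection of the fully deprotonated, hydrogen-bonded naphthol installs the directing group for the next step.

Step 3
Reactants: 3 1-methoxy-8-(methoxymethoxy)naphthalene
Product: 5 2-[8-methoxy-1-(methoxymethoxy)naphthalen-2-yl]-4,4,5,5-tetramethyl-1,3,2-dioxaborolane, via 2-naphthyllithium 4 (not isolated)
Conditions: n-BuLi, TMEDA, Et2O, 0 °C → rt; i-PrOBpin, −78 °C → rt; aq. NH4Cl
Reagents that add atoms: 2-isopropoxy-4,4,5,5-tetramethyl-1,3,2-dioxaborolane, CC(C)OB1OC(C)(C)C(C)(C)O1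
Why: Directed ortho-metalation should place lithium at C2 rather than C7 because the chelating OMOM group outranks OMe as a director, and the isopropoxy boronate traps the aryllithium as the pinacol ester.

Step 4
Reactants: 2 8-methoxynaphthalen-1-ol
Product: 6 4-bromo-8-methoxynaphthalen-1-ol
Conditions: NBS (1.0 equiv), MeCN, −20 → 0 °C
Reagents that add atoms: N-bromosuccinimide, O=C1CCC(=O)N1Br
Why: Electrophilic aromatic bromination should go para to the free hydroxyl (C4), since the hydroxyl activates its own ring more than the hydrogen-bond-accepting methoxy group activates the other.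

Step 5
Reactants: 6 4-bromo-8-methoxynaphthalen-1-ol
Product: 7 1-(benzyloxy)-4-bromo-8-methoxynaphthalene
Conditions: BnBr, K2CO3, DMF, 60 °C
Reagents that add atoms: benzyl bromide, BrCc1ccccc1
Why: Williamson benzylation of the naphthoxide gives an ether that survives hot acetic anhydride and is removed by hydrogenolysis at the end.

Step 6
Reactants: 7 1-(benzyloxy)-4-bromo-8-methoxynaphthalene
Product: 8 2-[4-(benzyloxy)-5-methoxynaphthalen-1-yl]-4,4,5,5-tetramethyl-1,3,2-dioxaborolane
Conditions: B2pin2, Pd(dppf)Cl2·CH2Cl2 (3 mol%), KOAc, 1,4-dioxane, 90 °C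
Reagents that add atoms: bis(pinacolato)diboron, CC1(C)OB(OC1(C)C)B1OC(C)(C)C(C)(C)O1
Why: Miyaura borylation of an aryl bromide is routine for 1-bromonaphthalenes and tolerates the benzyl and methyl ethers.

Step 7
Reactants: 9 2-bromo-5-hydroxybenzaldehyde
Product: 10 2-bromo-5-hydroxy-4-iodobenzaldehyde
Conditions: NIS (1.05 equiv), TsOH·H2O (10 mol%), MeCN, 0 °C → rt
Reagents that add atoms: N-iodosuccinimide, O=C1CCC(=O)N1I
Why: Electrophilic aromatic iodination should enter at C4, because the para position carries bromine and the other ortho position (C6) is wedged between OH and CHO; the second bromine enters at the same position on dibromination of 3-hydroxybenzaldehyde.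

Step 8
Reactants: 10 2-bromo-5-hydroxy-4-iodobenzaldehyde
Product: 11 5-(benzyloxy)-2-bromo-4-iodobenzaldehyde
Conditions: BnBr, K2CO3, DMF, rt
Reagents that add atoms: benzyl bromide, BrCc1ccccc1
Why: Williamson benzylation of an acidic phenol proceeds under mild carbonate conditions that leave the non-enolisable aldehyde alone.

Step 9
Reactants: 11 5-(benzyloxy)-2-bromo-4-iodobenzaldehyde; 5 2-[8-methoxy-1-(methoxymethoxy)naphthalen-2-yl]-4,4,5,5-tetramethyl-1,3,2-dioxaborolane
Product: 12 5-(benzyloxy)-2-bromo-4-[8-methoxy-1-(methoxymethoxy)naphthalen-2-yl]benzaldehyde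
Conditions: Pd(PPh3)4 (5 mol%), 2 M aq. K2CO3, DME, 60 °C
Reagents that add atoms: none
Why: In this Suzuki–Miyaura coupling each carbon–halogen bond has one formyl and one alkoxy group ortho or para, so the electronics are matched and zerovalent palladium should insert into C–I well before C–Br, forming the B2–A2 bond.

Step 10
Reactants: 12 5-(benzyloxy)-2-bromo-4-[8-methoxy-1-(methoxymethoxy)naphthalen-2-yl]benzaldehyde
Product: 13 5-(benzyloxy)-2-bromo-4-(1-hydroxy-8-methoxynaphthalen-2-yl)benzaldehyde
Conditions: 6 M aq. HCl, THF, 50 °C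
Reagents that add atoms: none
Why: Acid hydrolysis removes the aryl MOM acetal, the only acid-labile group present, before it could be exposed to hot acetic anhydride in step 14.

Step 11
Reactants: 13 5-(benzyloxy)-2-bromo-4-(1-hydroxy-8-methoxynaphthalen-2-yl)benzaldehyde
Product: 14 5-(benzyloxy)-4-[1-(benzyloxy)-8-methoxynaphthalen-2-yl]-2-bromobenzaldehyde
Conditions: BnBr, Cs2CO3, DMF, 50 °C
Reagents that add atoms: benzyl bromide, BrCc1ccccc1
Why: Williamson benzylation with the more soluble caesium naphthoxide should overcome the hindered, hydrogen-bonded hydroxyl.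

Step 12
Reactants: 14 5-(benzyloxy)-4-[1-(benzyloxy)-8-methoxynaphthalen-2-yl]-2-bromobenzaldehyde; 8 2-[4-(benzyloxy)-5-methoxynaphthalen-1-yl]-4,4,5,5-tetramethyl-1,3,2-dioxaborolane
Product: 15 5-(benzyloxy)-4-[1-(benzyloxy)-8-methoxynaphthalen-2-yl]-2-[4-(benzyloxy)-5-methoxynaphthalen-1-yl]benzaldehyde
Conditions: Pd(OAc)2 (5 mol%), SPhos (10 mol%), K3PO4, toluene–H2O (10:1), 90 °C
Reagents that add atoms: none
Why: Suzuki–Miyaura coupling of an ortho-formyl aryl bromide with a 1-naphthyl boronate is standard with a bulky biarylphosphine and forms the B4–C4 bond on a benzene ring that has no peri hydrogen.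

Step 13
Reactants: 15 5-(benzyloxy)-4-[1-(benzyloxy)-8-methoxynaphthalen-2-yl]-2-[4-(benzyloxy)-5-methoxynaphthalen-1-yl]benzaldehyde; 16 (2-carboxyethyl)triphenylphosphonium bromide
Product: 18 (3E)-4-{5-(benzyloxy)-4-[1-(benzyloxy)-8-methoxynaphthalen-2-yl]-2-[4-(benzyloxy)-5-methoxynaphthalen-1-yl]phenyl}but-3-enoic acid, via carboxylate ylide 17 (not isolated)
Conditions: 16 (1.5 equiv), NaN(SiMe3)2 (2.9 equiv), THF, −20 °C; 15, −20 °C → rt; 1 M HCl
Reagents that add atoms: none
Why: Wittig olefination of aryl aldehydes with this carboxylate-bearing ylide is the standard entry to 4-arylbut-3-enoic acids and should give mainly the E alkene; any Z isomer can be carried on, since step 14 equilibrates the geometry.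

Step 14
Reactants: 18 (3E)-4-{5-(benzyloxy)-4-[1-(benzyloxy)-8-methoxynaphthalen-2-yl]-2-[4-(benzyloxy)-5-methoxynaphthalen-1-yl]phenyl}but-3-enoic acid
Product: 23 8-(benzyloxy)-7-[1-(benzyloxy)-8-methoxynaphthalen-2-yl]-5-[4-(benzyloxy)-5-methoxynaphthalen-1-yl]naphthalen-1-yl acetate, via mixed anhydride 19 (not isolated), via styrylketene 20 (not isolated), via cyclohexadienone 21 (not isolated), via free naphthol 22 (not isolated)
Conditions: Ac2O, NaOAc (3 equiv), 140 °C, N2
Reagents that add atoms: acetic anhydride, CC(=O)OC(C)=O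
Why: Acetic anhydride turns the acid into mixed anhydride 19, whose reversible dienolate formation under acetate scrambles the B5=B6 geometry, and loss of acetic acid then gives the (Z)-styrylketene 20. A thermal disrotatory six-electron electrocyclisation of the B8a=B4a–B5=B6–B7=B8 triene joins the ketene carbon B8 to B8a and closes the six-membered ring B4a–B5–B6–B7–B8–B8a (equally an acylation of the arene ortho to the B1 ether); dienone 21 enolises to naphthol 22, which is acetylated to 23. The closest known reaction is the acetic anhydride/sodium acetate cyclisation of 4-arylbut-3-enoic acids and Stobbe half-esters to 1-naphthyl acetates, including closures ortho to an alkoxy group when the para position is blocked. The only stereocentre formed, B8a in 21, is lost on aromatisation, so no stereocontrol is needed. The selectivity required is the site of closure: B4, the other position ortho to the chain, is occupied by unit C, which also turns the chain towards B8a, and B8a is activated by the adjacent B1 benzyloxy group. The new B8 oxygen emerges as the only acylated oxygen among three benzyl and three methyl ethers, which settles the OH versus OMe differentiation of the peri pair on unit B.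

Step 15
Reactants: 23 8-(benzyloxy)-7-[1-(benzyloxy)-8-methoxynaphthalen-2-yl]-5-[4-(benzyloxy)-5-methoxynaphthalen-1-yl]naphthalen-1-yl acetate
Product: 22 8-(benzyloxy)-7-[1-(benzyloxy)-8-methoxynaphthalen-2-yl]-5-[4-(benzyloxy)-5-methoxynaphthalen-1-yl]naphthalen-1-ol
Conditions: K2CO3 (cat.), MeOH–THF, rt; aq. NH4Cl
Reagents that add atoms: none
Why: Base-catalysed transesterification (methanolysis) cleaves the aryl acetate alone and releases, now as an isolated compound, the naphthol that passed through step 14.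

Step 16
Reactants: 22 8-(benzyloxy)-7-[1-(benzyloxy)-8-methoxynaphthalen-2-yl]-5-[4-(benzyloxy)-5-methoxynaphthalen-1-yl]naphthalen-1-ol
Product: 24 1-(benzyloxy)-2-[1-(benzyloxy)-8-methoxynaphthalen-2-yl]-4-[4-(benzyloxy)-5-methoxynaphthalen-1-yl]-8-methoxynaphthalene
Conditions: MeI, K2CO3, DMF, 50 °C
Reagents that add atoms: iodomethane, CI
Why: Williamson O-methylation can only occur at B8–OH, the single free hydroxyl in the molecule.

Step 17
Reactants: 24 1-(benzyloxy)-2-[1-(benzyloxy)-8-methoxynaphthalen-2-yl]-4-[4-(benzyloxy)-5-methoxynaphthalen-1-yl]-8-methoxynaphthalene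
Product: 25 2-(1-hydroxy-8-methoxynaphthalen-2-yl)-4-(4-hydroxy-5-methoxynaphthalen-1-yl)-8-methoxynaphthalen-1-ol
Conditions: H2 (1 atm), 10% Pd/C, EtOAc–MeOH, rt
Reagents that add atoms: none
Why: Catalytic hydrogenolysis removes the three aryl benzyl ethers under neutral conditions that leave the methyl ethers and the naphthalene rings untouched.

**Compound list**

1 | naphthalene-1,8-diol | Oc1cccc2cccc(O)c12 | starting material
2 | 8-methoxynaphthalen-1-ol | COc1cccc2cccc(O)c12 | intermediate
3 | 1-methoxy-8-(methoxymethoxy)naphthalene | COCOc1cccc2cccc(OC)c12 | intermediate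
4 | [8-methoxy-1-(methoxymethoxy)naphthalen-2-yl]lithium | [Li]c1ccc2cccc(OC)c2c1OCOC | intermediate
5 | 2-[8-methoxy-1-(methoxymethoxy)naphthalen-2-yl]-4,4,5,5-tetramethyl-1,3,2-dioxaborolane | COCOc1c(B2OC(C)(C)C(C)(C)O2)ccc2cccc(OC)c12 | intermediate
6 | 4-bromo-8-methoxynaphthalen-1-ol | COc1cccc2c(Br)ccc(O)c12 | intermediate
7 | 1-(benzyloxy)-4-bromo-8-methoxynaphthalene | COc1cccc2c(Br)ccc(OCc3ccccc3)c12 | intermediate
8 | 2-[4-(benzyloxy)-5-methoxynaphthalen-1-yl]-4,4,5,5-tetramethyl-1,3,2-dioxaborolane | COc1cccc2c(B3OC(C)(C)C(C)(C)O3)ccc(OCc3ccccc3)c12 | intermediate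
9 | 2-bromo-5-hydroxybenzaldehyde | O=Cc1cc(O)ccc1Br | starting material
10 | 2-bromo-5-hydroxy-4-iodobenzaldehyde | O=Cc1cc(O)c(I)cc1Br | intermediate
11 | 5-(benzyloxy)-2-bromo-4-iodobenzaldehyde | O=Cc1cc(OCc2ccccc2)c(I)cc1Br | intermediate
12 | 5-(benzyloxy)-2-bromo-4-[8-methoxy-1-(methoxymethoxy)naphthalen-2-yl]benzaldehyde | O=Cc1cc(OCc2ccccc2)c(-c2ccc3cccc(OC)c3c2OCOC)cc1Br | intermediate
13 | 5-(benzyloxy)-2-bromo-4-(1-hydroxy-8-methoxynaphthalen-2-yl)benzaldehyde | O=Cc1cc(OCc2ccccc2)c(-c2ccc3cccc(OC)c3c2O)cc1Br | intermediate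
14 | 5-(benzyloxy)-4-[1-(benzyloxy)-8-methoxynaphthalen-2-yl]-2-bromobenzaldehyde | O=Cc1cc(OCc2ccccc2)c(-c2ccc3cccc(OC)c3c2OCc2ccccc2)cc1Br | intermediate
15 | 5-(benzyloxy)-4-[1-(benzyloxy)-8-methoxynaphthalen-2-yl]-2-[4-(benzyloxy)-5-methoxynaphthalen-1-yl]benzaldehyde | O=Cc1cc(OCc2ccccc2)c(-c2ccc3cccc(OC)c3c2OCc2ccccc2)cc1-c1ccc(OCc2ccccc2)c2c(OC)cccc12 | intermediate
16 | (2-carboxyethyl)triphenylphosphonium bromide | OC(=O)CC[P+](c1ccccc1)(c1ccccc1)c1ccccc1.[Br-] | starting material
17 | sodium 3-(triphenyl-λ5-phosphanylidene)propanoate | [Na+].[O-]C(=O)CC=P(c1ccccc1)(c1ccccc1)c1ccccc1 | intermediate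
18 | (3E)-4-{5-(benzyloxy)-4-[1-(benzyloxy)-8-methoxynaphthalen-2-yl]-2-[4-(benzyloxy)-5-methoxynaphthalen-1-yl]phenyl}but-3-enoic acid | OC(=O)C/C=C/c1cc(OCc2ccccc2)c(-c2ccc3cccc(OC)c3c2OCc2ccccc2)cc1-c1ccc(OCc2ccccc2)c2c(OC)cccc12 | intermediate
19 | acetic (3E)-4-{5-(benzyloxy)-4-[1-(benzyloxy)-8-methoxynaphthalen-2-yl]-2-[4-(benzyloxy)-5-methoxynaphthalen-1-yl]phenyl}but-3-enoic anhydride | CC(=O)OC(=O)C/C=C/c1cc(OCc2ccccc2)c(-c2ccc3cccc(OC)c3c2OCc2ccccc2)cc1-c1ccc(OCc2ccccc2)c2c(OC)cccc12 | intermediate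
20 | (3Z)-4-{5-(benzyloxy)-4-[1-(benzyloxy)-8-methoxynaphthalen-2-yl]-2-[4-(benzyloxy)-5-methoxynaphthalen-1-yl]phenyl}buta-1,3-dien-1-one | O=C=C/C=C\c1cc(OCc2ccccc2)c(-c2ccc3cccc(OC)c3c2OCc2ccccc2)cc1-c1ccc(OCc2ccccc2)c2c(OC)cccc12 | intermediate
21 | 8-(benzyloxy)-7-[1-(benzyloxy)-8-methoxynaphthalen-2-yl]-5-[4-(benzyloxy)-5-methoxynaphthalen-1-yl]naphthalen-1(8aH)-one (racemic, transient) | O=C1C=CC=C2C(c3ccc(OCc4ccccc4)c4c(OC)cccc34)=CC(c3ccc4cccc(OC)c4c3OCc3ccccc3)=C(OCc3ccccc3)C12 | intermediate
22 | 8-(benzyloxy)-7-[1-(benzyloxy)-8-methoxynaphthalen-2-yl]-5-[4-(benzyloxy)-5-methoxynaphthalen-1-yl]naphthalen-1-ol | Oc1cccc2c(-c3ccc(OCc4ccccc4)c4c(OC)cccc34)cc(-c3ccc4cccc(OC)c4c3OCc3ccccc3)c(OCc3ccccc3)c12 | intermediate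
23 | 8-(benzyloxy)-7-[1-(benzyloxy)-8-methoxynaphthalen-2-yl]-5-[4-(benzyloxy)-5-methoxynaphthalen-1-yl]naphthalen-1-yl acetate | CC(=O)Oc1cccc2c(-c3ccc(OCc4ccccc4)c4c(OC)cccc34)cc(-c3ccc4cccc(OC)c4c3OCc3ccccc3)c(OCc3ccccc3)c12 | intermediate
24 | 1-(benzyloxy)-2-[1-(benzyloxy)-8-methoxynaphthalen-2-yl]-4-[4-(benzyloxy)-5-methoxynaphthalen-1-yl]-8-methoxynaphthalene | COc1cccc2c(-c3ccc(OCc4ccccc4)c4c(OC)cccc34)cc(-c3ccc4cccc(OC)c4c3OCc3ccccc3)c(OCc3ccccc3)c12 | intermediate
25 | 2-(1-hydroxy-8-methoxynaphthalen-2-yl)-4-(4-hydroxy-5-methoxynaphthalen-1-yl)-8-methoxynaphthalen-1-ol | COc1cccc2ccc(-c3cc(-c4ccc(O)c5c(OC)cccc45)c4cccc(OC)c4c3O)c(O)c12 | target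

**Step count**

Total: 17 steps. Longest linear sequence: 12 steps (steps 1, 2, 3, 9, 10, 11, 12, 13, 14, 15, 16, 17, from naphthalene-1,8-diol through unit A).

**Steps most likely to fail**

1. Step 14. In the crowded acid the E to Z equilibration of the B5=B6 bond may be slower than loss of the ketene to dimerisation or acetate-induced oligomerisation, so that little material reaches the electrocyclisation. The fallback sets out from 18 and replaces the ketene closure by an acylation–dehydrogenation sequence that forms the same B8–B8a bond. Diimide (TsNHNH2, NaOAc, aqueous DME, reflux) should saturate the side-chain alkene without touching the benzyl ethers and give 4-{5-(benzyloxy)-4-[1-(benzyloxy)-8-methoxynaphthalen-2-yl]-2-[4-(benzyloxy)-5-methoxynaphthalen-1-yl]phenyl}butanoic acid F1. Trifluoroacetic anhydride in CH2Cl2 at 0 °C should then effect intramolecular Friedel–Crafts acylation at B8a, again the only free ortho position, to give the 1-tetralone F2. TMSOTf/Et3N should convert it into the trimethylsilyl enol ether F3, and Saegusa–Ito oxidation with Pd(OAc)2 in MeCN should give the naphthalen-1(4H)-one F4, which is the keto tautomer of the naphthol and should isomerise to it. The route is rejoined at 22, ready for step 16.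

2. Step 12. Transmetalation onto the ortho-formyl arylpalladium intermediate may be slow enough for the electron-rich naphthyl boronate to be consumed by protodeboronation. The fallback sets out from 14 and bromide 7 and reverses the roles of the partners, which also bypasses boronate 8. Miyaura borylation of 14 (B2pin2, Pd(dppf)Cl2·CH2Cl2, KOAc, dioxane) should give the 2-formylaryl pinacol boronate 5-(benzyloxy)-4-[1-(benzyloxy)-8-methoxynaphthalen-2-yl]-2-(4,4,5,5-tetramethyl-1,3,2-dioxaborolan-2-yl)benzaldehyde F5. This is then coupled with naphthyl bromide 7 (Pd(OAc)2, SPhos, K3PO4, toluene–H2O), so that the boron sits on the electron-poor ring and the sensitive naphthalene enters as the stable halide. The route is rejoined at 15.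

3. Step 9. The temperature needed for the doubly ortho-substituted coupling may erode the discrimination between C–I and C–Br, leading to coupling at both halogens, while the ortho-alkoxy boronate slowly protodeboronates. The fallback sets out from 3 and iodide 11 and replaces boron by zinc so that the coupling runs at room temperature. Aryllithium 4, generated as in step 3, is transmetalated with ZnCl2 in THF to the arylzinc chloride chloro[8-methoxy-1-(methoxymethoxy)naphthalen-2-yl]zinc F6. Negishi coupling of this with 11 (Pd(PPh3)4, THF, rt) should engage only the iodide and leave the aldehyde untouched. The route is rejoined at 12.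

**Further compounds**

F1 | step 14 | 4-{5-(benzyloxy)-4-[1-(benzyloxy)-8-methoxynaphthalen-2-yl]-2-[4-(benzyloxy)-5-methoxynaphthalen-1-yl]phenyl}butanoic acid | OC(=O)CCCc1cc(OCc2ccccc2)c(-c2ccc3cccc(OC)c3c2OCc2ccccc2)cc1-c1ccc(OCc2ccccc2)c2c(OC)cccc12
F2 | step 14 | 8-(benzyloxy)-7-[1-(benzyloxy)-8-methoxynaphthalen-2-yl]-5-[4-(benzyloxy)-5-methoxynaphthalen-1-yl]-3,4-dihydronaphthalen-1(2H)-one | O=C1CCCc2c(-c3ccc(OCc4ccccc4)c4c(OC)cccc34)cc(-c3ccc4cccc(OC)c4c3OCc3ccccc3)c(OCc3ccccc3)c12
F3 | step 14 | {[8-(benzyloxy)-7-[1-(benzyloxy)-8-methoxynaphthalen-2-yl]-5-[4-(benzyloxy)-5-methoxynaphthalen-1-yl]-3,4-dihydronaphthalen-1-yl]oxy}trimethylsilane | C[Si](C)(C)OC1=CCCc2c(-c3ccc(OCc4ccccc4)c4c(OC)cccc34)cc(-c3ccc4cccc(OC)c4c3OCc3ccccc3)c(OCc3ccccc3)c12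
F4 | step 14 | 8-(benzyloxy)-7-[1-(benzyloxy)-8-methoxynaphthalen-2-yl]-5-[4-(benzyloxy)-5-methoxynaphthalen-1-yl]naphthalen-1(4H)-one | O=C1C=CCc2c(-c3ccc(OCc4ccccc4)c4c(OC)cccc34)cc(-c3ccc4cccc(OC)c4c3OCc3ccccc3)c(OCc3ccccc3)c12
F5 | step 12 | 5-(benzyloxy)-4-[1-(benzyloxy)-8-methoxynaphthalen-2-yl]-2-(4,4,5,5-tetramethyl-1,3,2-dioxaborolan-2-yl)benzaldehyde | O=Cc1cc(OCc2ccccc2)c(-c2ccc3cccc(OC)c3c2OCc2ccccc2)cc1B1OC(C)(C)C(C)(C)O1
F6 | step 9 | chloro[8-methoxy-1-(methoxymethoxy)naphthalen-2-yl]zinc | Cl[Zn]c1ccc2cccc(OC)c2c1OCOC
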